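## Analysis of the target

The target 32 is a C25 carbocyclic acid built on a cyclohexane, numbered here C1 (quaternary, bearing CO2H and the 4-methylpent-3-enyl chain), C2 (CH), C3 and C4 (CH2), C5 (spiro carbon of the oxirane) and C6 (CH). A nine-carbon bridge C1′–C9′ runs from C2 to C6 and holds two Z-trisubstituted alkenes (C2′=C3′ and C6′=C7′, each with a methyl group), so that C2, C1, C6 and the bridge form a twelve-membered ring (a bicyclo[9.3.1]pentadecadiene). There are four stereocentres, C1, C2, C5 and C6 (S, R, S and R in this numbering). The carboxyl on C1 is cis to C1′ on C2 and trans to C9′ on C6, so the bridge spans the six-membered ring in a trans fashion; the oxirane oxygen lies on the face of C9′ and its CH2 on the face of the carboxyl. The oxirane sits γ to a free carboxylic acid and is opened by acid with lactone formation. The three trisubstituted alkenes are exposed to electrophilic oxidants and to positional or E/Z isomerisation. The carboxyl sits on a fully substituted carbon between two methines, so an ordinary ester there cannot be saponified at the end. The hard problems are the quaternary C1 with its two substituted neighbours, the trans-bridged twelve-membered ring, and the late oxirane. The strategy rests on one feature: C2 and C5 are 1,4-related, C2 carries a two-carbon unit (C1′–C2′) on the carboxyl face and C5 carries the only ring heteroatom. Joining C2′ to C5 turns the cyclohexane into a bicyclo[2.2.2]octan-2-one, whose C1–C6 edge is the endo adduct of an E-2-alkyl-enal with a 2-silyloxycyclohexa-1,3-diene.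

## Retrosynthetic reasoning

The oxirane is made last. In 32 the C5–CH2 bond and the C–O bond of the oxirane are cut, which leads to keto acid 31 and a Corey–Chaykovsky methylene transfer. Electrophilic epoxidation of a C5 methylene compound could not tell four alkenes apart, whereas a nucleophilic methylene donor touches only the carbonyl group. The forward step has to bring the CH2 group in from the carboxyl face.

Keto acid 31 comes from alcohol 30 by oxidation; the configuration of the C5 carbinol is therefore irrelevant. Acid and alcohol in 30 are masked in 29 as a 2-(trimethylsilyl)ethyl ester and a silyl ether, so that one fluoride treatment frees both without hydroxide or acid. 29 comes from sulfone 28 by reductive desulfonylation.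

In 28 the C4′–C5′ bond is cut, which gives the open-chain bromo sulfone 27. This is the one bond of the bridge that lies between the two alkenes and is allylic on both sides. Both Z-alkenes can therefore be made before ring closure, and the twelve-membered ring is closed by an sp3–sp3 alkylation in which no alkene geometry is at stake. The forward reaction has to favour ring closure over intermolecular alkylation.

The C2′=C3′ alkene of 27 is cut next: bromide 27 comes from alcohol 26 and ester 25, and 25 from aldehyde 23 and phosphonate 24 by a Still–Gennari olefination. This sets the second Z-alkene under reagent control and reduces the C2 arm to an acetaldehyde unit.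

The C2–CH2–CHO arm of 23 and the oxygen on C5 are the two ends of a lactone. Through Weinreb amides 22 and 21 they lead back to lactone 20, the Baeyer–Villiger product of ketone 19. Reconnecting C2′ to C5 in this way removes one stereochemical problem, because the cis relation of the C2 arm and the C5 oxygen becomes a consequence of the bicycle.

Ketone 19 is the ester of acid 18, which comes from keto aldehyde 17 by oxidation. In 17 the bonds C1–C2 and C6–C5 are cut in a retro-[4+2] sense, which gives enal 13 and diene 15. This is the central simplification: one cycloaddition closes the cyclohexane and sets C1, C2 and C6 from two achiral fragments, and the C6 arm already holds C5′–C9′ with its Z-alkene. The phenylsulfonyl group needed for the ring closure of 27 is placed on this arm from the start instead of a protected alcohol. It is inert to every step up to 27 and spares a deprotection, a bromination and a sulfination late in the route. The forward reaction needs endo, regio and facial selectivity.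

Enal 13 is cut at its C=C bond into imine 5 and aldehyde 10 (directed aldol condensation). Aldehyde 10 comes from nerol 6 through bromide 7, sulfone 8 and epoxide 9. Imine 5 comes from imine 3 (made from acetaldehyde 1 and cyclohexylamine 2) and bromide 4. Diene 15 is the kinetic silyl dienol ether of cyclohex-2-enone 14.

## Alternatives that were turned down

Alternative 1: The disconnection is the C4′–C5′ bond of the bridge. In the forward key step an α-sulfonyl carbanion at C5′ displaces a Z-allylic bromide at C4′ and closes the twelve-membered ring, giving the macrobicyclic sulfone A1 (C5 ketone as dioxolane, methyl ester on C1). In its favour, both Z-alkenes are made beforehand, sulfonyl-stabilised allyl anions keep their geometry, and this type of ring closure is well established for terpenoid macrocycles. Against it, the disconnection addresses only the bridge. The cyclohexane with its quaternary C1 between C2 and C6 must already exist and the plan does not say how it is made. The methyl ester on C1 in A1 would have to be cleaved next to an oxirane or a ketone, and the dioxolane needs an acidic release. On the ring closure itself this alternative is exactly as strong as the chosen strategy, which uses the same bond formation in step 19 (A1 corresponds to 28). What the chosen strategy adds is the answer to the harder question, the stereocontrolled core, and a carboxyl protecting group that fluoride removes.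

Alternative 2: The disconnection is the C1–C6 bond of the cyclohexane. In the forward key step, anodic oxidation of a lactone silyl ketene acetal gives a radical cation that is trapped by a tethered silyl enol ether, which closes the cyclohexanone cis-fused to the lactone and gives A2. In its favour, the C5 ketone arrives in the oxidation state needed for the oxirane, with no Baeyer–Villiger step and no redox change at C5, and on this point it is stronger than the chosen route. The cis ring fusion also guarantees the cis relation of the carboxyl and C1′, and the lactone protects the carboxyl. Against it, a quaternary–tertiary bond must form between two hindered enol carbons, and the electron-rich 4-methylpent-3-enyl alkene can be oxidised itself or can trap the radical cation. The configuration at C6 (α to the ketone) is set without a clear bias, and the absolute configuration has to come from a separately made chiral lactone. Both arms in A2 are short oxygenated stubs, so both Z-alkenes and the whole bridge still have to be built. In place of the direct C5 ketone, the chosen strategy offers convergence (C5′–C9′ with its Z-alkene comes in with the dienophile), suprafacial control of C1/C6, and catalyst control of absolute configuration.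

Alternative 3: The disconnection is the C1–C2 bond, cut as a [3,3] shift. In the forward key step the silyl ketene acetal of a tetrasubstituted δ-lactone rearranges through a ring-enforced boat transition state (Ireland–Claisen ring contraction), which closes the cyclohexene and frees the C1 carboxyl in A3. In its favour, the rearrangement is intramolecular and transfers chirality reliably. On certainty of the C1/C2 relation it is stronger than an intermolecular cycloaddition, whose outcome depends on endo/exo preference. It also gives the free acid without an oxidation. Against it, the stereochemical burden is moved into a linear synthesis of a lactone that already carries the C5 and C6 centres and a defined alkene. Enolising an α-branched lactone to a fully substituted ketene acetal is difficult, as is forming a quaternary centre between two substituted carbons. A3 also contains a ring alkene (C3=C4) that the target lacks and that would have to be reduced beside a vinyl group and a trisubstituted alkene. Both arms are stubs, so two Z-selective olefinations and the ring closure remain. In place of its stereochemical certainty, the chosen strategy offers step economy: the ring and three stereocentres form in one catalytic step, there is no superfluous unsaturation, and one Z-alkene is taken from nerol.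

Key step: step 9

Assumption: the sense of induction of the oxazaborolidinium catalyst is taken from the usual model (formyl C–H···O contact, s-trans enal, one face covered by an aryl group). By this model the (S)-catalyst exposes the re face of the α-carbon, so the (R)-catalyst is specified. If the sense proved opposite, the antipodal catalyst would be used with no other change.

## Route

Step 1
Reactants: 1 acetaldehyde; 2 cyclohexylamine
Product: 3 (E)-N-cyclohexylethanimine
Conditions: neat, 0 °C; KOH pellets; distillation
Reagents that add atoms: none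
Why: Imine condensation; KOH takes up the water. The imine is an acetaldehyde enolate equivalent that cannot self-condense.

Step 2
Reactants: 3 (E)-N-cyclohexylethanimine; 4 5-bromo-2-methylpent-2-ene
Product: 5 (E)-N-cyclohexyl-6-methylhept-5-en-1-imine
Conditions: LiN(iPr)2, THF, −78 → 0 °C; then 4, −78 °C → rt
Reagents that add atoms: none
Why: Metalloenamine C-alkylation (SN2) with a primary homoallylic bromide; the aza-enolate reacts once at the former methyl carbon.

Step 3
Reactants: 6 nerol
Product: 7 neryl bromide [(2Z)-1-bromo-3,7-dimethylocta-2,6-diene]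
Conditions: PBr3 (0.4 equiv), Et2O, −20 → 0 °C
Reagents that add atoms: phosphorus tribromide, BrP(Br)Br
Why: Conversion of a primary allylic alcohol into the bromide; at low temperature the substitution is direct, so the Z-alkene should be kept.

Step 4
Reactants: 7 neryl bromide
Product: 8 neryl phenyl sulfone [{[(2Z)-3,7-dimethylocta-2,6-dien-1-yl]sulfonyl}benzene]
Conditions: PhSO2Na, DMF, 0 °C → rt
Reagents that add atoms: sodium benzenesulfinate, [Na+].[O-]S(=O)c1ccccc1
Why: S-alkylation of the sulfinate (SN2) at the primary allylic carbon; the alkene geometry is not involved.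

Step 5
Reactants: 8 neryl phenyl sulfone
Product: 9 racemic 2,2-dimethyl-3-[(3Z)-3-methyl-5-(phenylsulfonyl)pent-3-en-1-yl]oxirane
Conditions: mCPBA (1.05 equiv), NaHCO3, CH2Cl2, 0 °C
Reagents that add atoms: 3-chloroperoxybenzoic acid, OOC(=O)c1cccc(Cl)c1
Why: Prilezhaev epoxidation; the distal trisubstituted alkene is much more nucleophilic than the alkene deactivated by the allylic sulfonyl group. The new stereocentre is racemic and is lost in step 6.

Step 6
Reactants: 9 epoxide
Product: 10 (4Z)-4-methyl-6-(phenylsulfonyl)hex-4-enal
Conditions: H5IO6 (1.2 equiv), THF/Et2O, 0 °C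
Reagents that add atoms: none
Why: Periodic acid opens the epoxide to the glycol and cleaves it in one pot (glycol cleavage), releasing acetone; the sulfone and the Z-alkene are inert to the acid.

Step 7
Reactants: 5 (E)-N-cyclohexyl-6-methylhept-5-en-1-imine; 10 (4Z)-4-methyl-6-(phenylsulfonyl)hex-4-enal
Product: 13 (2E,6Z)-6-methyl-2-(4-methylpent-3-en-1-yl)-8-(phenylsulfonyl)octa-2,6-dienal, via β-hydroxy imine 11 (not isolated), via β-hydroxy aldehyde 12 (not isolated)
Conditions: 5 (1.3 equiv), LiN(iPr)2, THF, 0 °C; 10, −78 °C; then aq. oxalic acid, THF, rt → 50 °C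
Reagents that add atoms: water, O
Why: Directed aldol addition of the lithiated imine followed by hydrolysis and dehydration; at −78 °C addition to the aldehyde should be faster than proton transfer from the sulfone. Acid-mediated dehydration is under thermodynamic control and gives the E-enal (formyl trans to the β-chain).

Step 8
Reactants: 14 cyclohex-2-en-1-one
Product: 15 2-(tert-butyldimethylsilyloxy)cyclohexa-1,3-diene
Conditions: LiN(iPr)2, THF, −78 °C; tBuMe2SiOTf, −78 °C → rt
Reagents that add atoms: tert-butyldimethylsilyl trifluoromethanesulfonate, CC(C)(C)[Si](C)(C)OS(=O)(=O)C(F)(F)F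
Why: Kinetic deprotonation at the α′-carbon gives the cross-conjugated dienolate, which is silylated on oxygen.

Step 9
Reactants: 13 (2E,6Z)-6-methyl-2-(4-methylpent-3-en-1-yl)-8-(phenylsulfonyl)octa-2,6-dienal; 15 2-(tert-butyldimethylsilyloxy)cyclohexa-1,3-diene
Product: 17 2-(4-methylpent-3-en-1-yl)-3-[(3Z)-3-methyl-5-(phenylsulfonyl)pent-3-en-1-yl]-5-oxobicyclo[2.2.2]octane-2-carbaldehyde (formyl syn to the oxo bridge, arm on the neighbouring carbon trans to formyl), via silyl enol ether cycloadduct 16 (not isolated)
Conditions: (R)-1-(2-methylphenyl)-3,3-diphenyltetrahydro-1H,3H-pyrrolo[1,2-c][1,3,2]oxazaborole (20 mol%), HN(SO2CF3)2 (20 mol%), 15 (2 equiv), CH2Cl2, −78 → −40 °C; then 1 M HCl, THF, 0 °C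
Reagents that add atoms: none
Why: The protonated oxazaborolidine binds the formyl oxygen of s-trans 13 and the electron-rich diene 15 adds in a concerted but highly asynchronous [4+2] cycloaddition, whose stepwise limit is a Mukaiyama–Michael addition followed by conjugate closure of the enolate onto the silylated enone (a double Michael sequence that forms the same two bonds); the closest known reaction type is the oxazaborolidinium-catalysed Diels–Alder reaction of 2-silyloxy-1,3-dienes with α-substituted enals. The cyclohexane C1–C6 is closed by this intermolecular [4+2] ring formation (bonds C1–C2 and C6–C5) inside a bicyclo[2.2.2]octene. Regiochemistry follows from the diene polarisation: the terminus next to the silyloxy carbon (future C5) carries the largest HOMO coefficient and bonds to the β-carbon C6, so that the formyl-bearing carbon becomes C1 next to the future C2. The cis relation of the 4-methylpent-3-enyl chain on C1 and the arm on C6 (formyl trans to the arm) is the E geometry of 13 carried over by suprafacial addition. The relation of C1 to the bridgeheads is set by endo placement of the coordinated formyl group under the enol ether bridge, which is also the sterically better mode because the exo mode would push the C6 arm under the bulky silyloxy group. The bridgeheads C2 and C5 are fixed relative to each other by the bicycle, and the absolute configuration is set by the catalyst, whose aryl group covers one face of the bound enal so that the diene adds to the si face at C1 (priorities formyl > C6 > chain CH2). The step needs endo, regio and facial selectivity at the same time; the acidic work-up hydrolyses the enol ether 16 to the ketone, and neither the non-enolisable aldehyde nor the bridgehead-flanked ketone can epimerise.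

Step 10
Reactants: 17 keto aldehyde
Product: 18 2-(4-methylpent-3-en-1-yl)-3-[(3Z)-3-methyl-5-(phenylsulfonyl)pent-3-en-1-yl]-5-oxobicyclo[2.2.2]octane-2-carboxylic acid
Conditions: NaClO2, NaH2PO4, 2-methylbut-2-ene, tBuOH/H2O, 0 °C → rt
Reagents that add atoms: sodium chlorite, [Na+].[O-]Cl=O
Why: Pinnick oxidation; chlorite oxidises only the aldehyde, the alkene scavenger traps hypochlorous acid, and the ketone, sulfone and alkenes are left alone.

Step 11
Reactants: 18 keto acid
Product: 19 2-(trimethylsilyl)ethyl 2-(4-methylpent-3-en-1-yl)-3-[(3Z)-3-methyl-5-(phenylsulfonyl)pent-3-en-1-yl]-5-oxobicyclo[2.2.2]octane-2-carboxylate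
Conditions: Me3SiCH2CH2OH, PPh3, iPrO2CN=NCO2iPr, THF, 0 °C → rt
Reagents that add atoms: 2-(trimethylsilyl)ethanol, C[Si](C)(C)CCO
Why: Mitsunobu esterification; the carboxylate attacks the activated primary alcohol, so the crowding around the acid carbonyl does not matter. This ester is chosen because fluoride cleaves it later by fragmentation, with no attack on the hindered carbonyl.

Step 12
Reactants: 19 keto ester
Product: 20 lactone (2-oxabicyclo[3.2.2]nonan-3-one; oxygen inserted between the carbonyl and the bridgehead C5)
Conditions: Me3SiOOSiMe3, Me3SiOTf (10 mol%), CH2Cl2, −78 → −40 °C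
Reagents that add atoms: bis(trimethylsilyl) peroxide, C[Si](C)(C)OO[Si](C)(C)C
Why: Baeyer–Villiger oxidation with a silyl peroxide, which contains no peracid and therefore should not epoxidise the alkenes. The more substituted bridgehead carbon migrates with retention, so the oxygen on C5 takes the place of the former bridge, cis to the C2 arm.

Step 13
Reactants: 20 lactone
Product: 21 2-(trimethylsilyl)ethyl 5-hydroxy-2-{2-[methoxy(methyl)amino]-2-oxoethyl}-1-(4-methylpent-3-en-1-yl)-6-[(3Z)-3-methyl-5-(phenylsulfonyl)pent-3-en-1-yl]cyclohexane-1-carboxylate (ester, C2 chain and C5 hydroxyl cis; C6 chain trans to them)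
Conditions: MeNH(OMe)·HCl, AlMe3, CH2Cl2, 0 °C → rt; aq. KNaC4H4O6
Reagents that add atoms: N,O-dimethylhydroxylamine hydrochloride, CNOC.Cl
Why: Weinreb aminolysis of the strained seven-membered lactone by the aluminium amide; the hindered C1 ester is not attacked. The C5 oxygen is released as a weakly nucleophilic aluminium alkoxide, which should not acylate onto the C1 ester.

Step 14
Reactants: 21 hydroxy Weinreb amide
Product: 22 C5 tert-butyldimethylsilyl ether of 21
Conditions: tBuMe2SiOTf, 2,6-lutidine, CH2Cl2, −78 → 0 °C
Reagents that add atoms: tert-butyldimethylsilyl trifluoromethanesulfonate, CC(C)(C)[Si](C)(C)OS(=O)(=O)C(F)(F)F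
Why: Silylation of a hindered secondary alcohol with the silyl triflate; the ether removes the neighbouring-group risk between the C5 oxygen and the C1 ester.

Step 15
Reactants: 22 silyl ether Weinreb amide
Product: 23 aldehyde: 2-(trimethylsilyl)ethyl 5-(tert-butyldimethylsilyloxy)-1-(4-methylpent-3-en-1-yl)-6-[(3Z)-3-methyl-5-(phenylsulfonyl)pent-3-en-1-yl]-2-(2-oxoethyl)cyclohexane-1-carboxylate
Conditions: iBu2AlH (1.3 equiv), THF, −78 °C; aq. KNaC4H4O6
Reagents that add atoms: none
Why: Reduction of the Weinreb amide stops at the chelated tetrahedral intermediate and gives the aldehyde on work-up; the neopentyl-type C1 ester reacts much more slowly at −78 °C.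

Step 16
Reactants: 23 aldehyde; 24 ethyl 2-[bis(2,2,2-trifluoroethoxy)phosphoryl]propanoate
Product: 25 Z-enoate: C2 arm is (2Z)-4-ethoxy-3-methyl-4-oxobut-2-en-1-yl
Conditions: 24, KN(SiMe3)2, 18-crown-6, THF, −78 °C
Reagents that add atoms: none
Why: Still–Gennari olefination; the electron-poor phosphonate and the dissociated potassium counter-ion make elimination faster than adduct equilibration, so the Z-trisubstituted enoate (ester cis to C1′) is formed.

Step 17
Reactants: 25 Z-enoate
Product: 26 Z-allylic alcohol: C2 arm is (2Z)-4-hydroxy-3-methylbut-2-en-1-yl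
Conditions: iBu2AlH (2.5 equiv), CH2Cl2, −78 °C; aq. KNaC4H4O6
Reagents that add atoms: none
Why: 1,2-Reduction of the conjugated ester to the allylic alcohol leaves the alkene geometry unchanged; the hindered C1 ester should survive at −78 °C.

Step 18
Reactants: 26 Z-allylic alcohol
Product: 27 Z-allylic bromide: C2 arm is (2Z)-4-bromo-3-methylbut-2-en-1-yl
Conditions: CBr4, PPh3, 2,6-lutidine, CH2Cl2, −30 → 0 °C
Reagents that add atoms: tetrabromomethane, BrC(Br)(Br)Br
Why: Appel bromination; direct displacement at the primary allylic carbon under neutral conditions avoids allylic transposition and Z/E isomerisation.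

Step 19
Reactants: 27 Z-allylic bromide
Product: 28 macrocyclic sulfone: twelve-membered ring closed through C4′–C5′, PhSO2 on C5′ (both epimers), C2′=C3′ and C6′=C7′ both Z, C1 2-(trimethylsilyl)ethyl ester, C5 silyl ether
Conditions: NaN(SiMe3)2 (1.3 equiv), THF, −20 → 0 °C, slow addition of 27 (final 1 mM)
Reagents that add atoms: none
Why: Intramolecular SN2 alkylation of the sulfonyl-stabilised allyl carbanion by the allylic bromide under high dilution; the anion reacts at its α-carbon and keeps the Z geometry. The new centre at C5′ is not controlled and is removed in step 20.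

Step 20
Reactants: 28 macrocyclic sulfone
Product: 29 protected macrocycle: 2-(trimethylsilyl)ethyl ester and C5 tert-butyldimethylsilyl ether of 30
Conditions: Na(Hg) (6%), Na2HPO4, MeOH/THF, −20 °C
Reagents that add atoms: none
Why: Reductive desulfonylation by electron transfer; the allyl anion should be protonated at its less substituted end C5′, which leaves the trisubstituted C6′=C7′ alkene in place. The ester and the silyl ether are inert to the buffered amalgam.

Step 21
Reactants: 29 protected macrocycle
Product: 30 hydroxy acid (C5 hydroxyl cis to the C1 carboxyl)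
Conditions: Bu4NF (5 equiv), THF, rt → 40 °C; aq. NH4Cl
Reagents that add atoms: none
Why: Fluoride fragments the 2-(trimethylsilyl)ethyl ester (loss of ethylene) whatever the hindrance at the carbonyl, and cleaves the silyl ether. The ester should fragment before the hindered silyl ether is cleaved, so the C5 alkoxide meets a carboxylate and cannot lactonise.

Step 22
Reactants: 30 hydroxy acid
Product: 31 macrocyclic keto acid (C5 ketone)
Conditions: Dess–Martin periodinane, NaHCO3, CH2Cl2, 0 °C → rt
Reagents that add atoms: none
Why: Dess–Martin oxidation of the secondary alcohol under buffered conditions that tolerate the carboxylic acid and the alkenes and should not epimerise C6.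

Step 23
Reactants: 31 macrocyclic keto acid
Product: 32 target CNP0116395.1 (oxirane oxygen cis to C9′, oxirane CH2 cis to the carboxyl)
Conditions: 31, KN(SiMe3)2 (1.0 equiv), THF, −10 °C; then Me2S=CH2 [from Me3SI and KN(SiMe3)2, 3 equiv], THF, −10 → 10 °C; aq. NaH2PO4
Reagents that add atoms: trimethylsulfonium iodide, C[S+](C)C.[I-]
Why: Corey–Chaykovsky epoxidation on the preformed carboxylate; addition of the sulfonium ylide is irreversible and sterically governed. The ring face opposite the carboxylate carries both the C9′ substituent on the neighbouring C6 and the 1,3-related 4-methylpent-3-enyl chain, and in either chair one of them is axial there. The methylene should therefore enter cis to the carboxylate, and ring closure of the betaine places the oxygen cis to C9′ as in the target.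

## Compound list

1 | acetaldehyde | CC=O | starting material
2 | cyclohexylamine | NC1CCCCC1 | starting material
3 | (E)-N-cyclohexylethanimine | C/C=N/C1CCCCC1 | intermediate
4 | 5-bromo-2-methylpent-2-ene | CC(C)=CCCBr | starting material
5 | (E)-N-cyclohexyl-6-methylhept-5-en-1-imine | CC(C)=CCCC/C=N/C1CCCCC1 | intermediate
6 | nerol, (2Z)-3,7-dimethylocta-2,6-dien-1-ol | CC(C)=CCC/C(C)=C\CO | starting material
7 | neryl bromide, (2Z)-1-bromo-3,7-dimethylocta-2,6-diene | CC(C)=CCC/C(C)=C\CBr | intermediate
8 | neryl phenyl sulfone, {[(2Z)-3,7-dimethylocta-2,6-dien-1-yl]sulfonyl}benzene | CC(C)=CCC/C(C)=C\CS(=O)(=O)c1ccccc1 | intermediate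
9 | racemic 2,2-dimethyl-3-[(3Z)-3-methyl-5-(phenylsulfonyl)pent-3-en-1-yl]oxirane | CC1(C)OC1CC/C(C)=C\CS(=O)(=O)c1ccccc1 | intermediate
10 | (4Z)-4-methyl-6-(phenylsulfonyl)hex-4-enal | O=CCC/C(C)=C\CS(=O)(=O)c1ccccc1 | intermediate
11 | β-hydroxy imine, N-cyclohexyl imine of 12 (diastereomer mixture) | CC(C)=CCCC(/C=N/C1CCCCC1)C(O)CC/C(C)=C\CS(=O)(=O)c1ccccc1 | intermediate
12 | β-hydroxy aldehyde, (6Z)-3-hydroxy-6-methyl-2-(4-methylpent-3-en-1-yl)-8-(phenylsulfonyl)oct-6-enal (diastereomer mixture) | CC(C)=CCCC(C=O)C(O)CC/C(C)=C\CS(=O)(=O)c1ccccc1 | intermediate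
13 | (2E,6Z)-6-methyl-2-(4-methylpent-3-en-1-yl)-8-(phenylsulfonyl)octa-2,6-dienal | CC(C)=CCC/C(C=O)=C\CC/C(C)=C\CS(=O)(=O)c1ccccc1 | intermediate
14 | cyclohex-2-en-1-one | O=C1C=CCCC1 | starting material
15 | 2-(tert-butyldimethylsilyloxy)cyclohexa-1,3-diene | C[Si](C)(OC1=CCCC=C1)C(C)(C)C | intermediate
16 | silyl enol ether cycloadduct, 5-(tert-butyldimethylsilyloxy)bicyclo[2.2.2]oct-5-ene-2-carbaldehyde with the substituents of 17 | CC(C)=CCC[C@]1(C=O)[C@@H]2CC[C@@H](C(O[Si](C)(C)C(C)(C)C)=C2)[C@@H]1CC/C(C)=C\CS(=O)(=O)c3ccccc3 | intermediate
17 | 2-(4-methylpent-3-en-1-yl)-3-[(3Z)-3-methyl-5-(phenylsulfonyl)pent-3-en-1-yl]-5-oxobicyclo[2.2.2]octane-2-carbaldehyde, formyl endo | CC(C)=CCC[C@]1(C=O)[C@@H]2CC[C@@H](C(=O)C2)[C@@H]1CC/C(C)=C\CS(=O)(=O)c3ccccc3 | intermediate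
18 | corresponding bicyclo[2.2.2]octane-2-carboxylic acid | CC(C)=CCC[C@]1(C(=O)O)[C@@H]2CC[C@@H](C(=O)C2)[C@@H]1CC/C(C)=C\CS(=O)(=O)c3ccccc3 | intermediate
19 | 2-(trimethylsilyl)ethyl ester of 18 | CC(C)=CCC[C@]1(C(=O)OCC[Si](C)(C)C)[C@@H]2CC[C@@H](C(=O)C2)[C@@H]1CC/C(C)=C\CS(=O)(=O)c3ccccc3 | intermediate
20 | Baeyer–Villiger lactone, 2-oxabicyclo[3.2.2]nonan-3-one | CC(C)=CCC[C@]1(C(=O)OCC[Si](C)(C)C)[C@@H]2CC[C@@H](OC(=O)C2)[C@@H]1CC/C(C)=C\CS(=O)(=O)c3ccccc3 | intermediate
21 | hydroxy Weinreb amide (cyclohexane; C1 ester, C2 chain and C5 OH cis) | CC(C)=CCC[C@]1(C(=O)OCC[Si](C)(C)C)[C@@H](CC(=O)N(C)OC)CC[C@@H](O)[C@@H]1CC/C(C)=C\CS(=O)(=O)c3ccccc3 | intermediate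
22 | C5 tert-butyldimethylsilyl ether of 21 | CC(C)=CCC[C@]1(C(=O)OCC[Si](C)(C)C)[C@@H](CC(=O)N(C)OC)CC[C@@H](O[Si](C)(C)C(C)(C)C)[C@@H]1CC/C(C)=C\CS(=O)(=O)c3ccccc3 | intermediate
23 | aldehyde, C2 arm 2-oxoethyl | CC(C)=CCC[C@]1(C(=O)OCC[Si](C)(C)C)[C@@H](CC=O)CC[C@@H](O[Si](C)(C)C(C)(C)C)[C@@H]1CC/C(C)=C\CS(=O)(=O)c3ccccc3 | intermediate
24 | ethyl 2-[bis(2,2,2-trifluoroethoxy)phosphoryl]propanoate | CCOC(=O)C(C)P(=O)(OCC(F)(F)F)OCC(F)(F)F | starting material
25 | Z-enoate, C2 arm (2Z)-4-ethoxy-3-methyl-4-oxobut-2-en-1-yl | CC(C)=CCC[C@]1(C(=O)OCC[Si](C)(C)C)[C@@H](C/C=C(/C)C(=O)OCC)CC[C@@H](O[Si](C)(C)C(C)(C)C)[C@@H]1CC/C(C)=C\CS(=O)(=O)c3ccccc3 | intermediate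
26 | Z-allylic alcohol, C2 arm (2Z)-4-hydroxy-3-methylbut-2-en-1-yl | CC(C)=CCC[C@]1(C(=O)OCC[Si](C)(C)C)[C@@H](C/C=C(/C)CO)CC[C@@H](O[Si](C)(C)C(C)(C)C)[C@@H]1CC/C(C)=C\CS(=O)(=O)c3ccccc3 | intermediate
27 | Z-allylic bromide, C2 arm (2Z)-4-bromo-3-methylbut-2-en-1-yl | CC(C)=CCC[C@]1(C(=O)OCC[Si](C)(C)C)[C@@H](C/C=C(/C)CBr)CC[C@@H](O[Si](C)(C)C(C)(C)C)[C@@H]1CC/C(C)=C\CS(=O)(=O)c3ccccc3 | intermediate
28 | macrocyclic sulfone (PhSO2 on C5′, both epimers) | CC(C)=CCC[C@]1(C(=O)OCC[Si](C)(C)C)[C@H]2C/C=C(/C)CC(S(=O)(=O)c3ccccc3)/C=C(/C)CC[C@H]1[C@@H](CC2)O[Si](C)(C)C(C)(C)C | intermediate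
29 | protected macrocycle (2-(trimethylsilyl)ethyl ester, C5 silyl ether) | CC(C)=CCC[C@]1(C(=O)OCC[Si](C)(C)C)[C@H]2C/C=C(/C)CC/C=C(/C)CC[C@H]1[C@@H](CC2)O[Si](C)(C)C(C)(C)C | intermediate
30 | macrocyclic hydroxy acid | CC(C)=CCC[C@]1(C(=O)O)[C@H]2C/C=C(/C)CC/C=C(/C)CC[C@H]1[C@@H](CC2)O | intermediate
31 | macrocyclic keto acid | CC(C)=CCC[C@]1(C(=O)O)[C@H]2C/C=C(/C)CC/C=C(/C)CC[C@H]1C(=O)CC2 | intermediate
32 | CNP0116395.1, spiro-oxirane acid | CC(C)=CCC[C@]1(C(=O)O)[C@H]2C/C=C(/C)CC/C=C(/C)CC[C@H]1[C@@]1(CC2)CO1 | target

## Step count and least certain steps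

Total: 23 steps. Longest linear sequence: 20 steps (nerol 6 to 32: steps 3–7 and 9–23).

Step 9 (key step). The trisubstituted enal is a poor dienophile. The reaction may stop after the first C–C bond (Michael stage), or a catalyst-free, silyl-cation-promoted background reaction may take over, which would erode both endo and enantioselectivity. The fallback gives up catalyst control and sets out from 13 with 15. HN(SO2CF3)2 (5 mol%) in CH2Cl2 at −78 °C gives the racemic silyl enol ether cycloadduct F1, and hydrolysis as in step 9 gives the racemic keto aldehyde F2. Oxidation as in step 10 gives the racemic acid F3, which is resolved by crystallising the 1-phenylethylammonium salt F4 (the amine is used as the enantiomer that gives the less soluble salt with the wanted acid). Acidification of F4 returns to the route at 18.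

Step 19. Intermolecular alkylation or base-induced loss of HBr from the allylic bromide may outrun closure of the trans-bridged twelve-membered ring. The fallback closes the ring at C3′–C4′ by a B-alkyl Suzuki coupling and sets out from 23. Olefination with the ylide from (1-iodoethyl)triphenylphosphonium iodide and NaN(SiMe3)2 at −78 °C (Stork–Zhao type) gives the Z-vinyl iodide F5. Deprotonation of the sulfone with KN(SiMe3)2 and alkylation with Bu3SnCH2I gives the β-stannyl sulfone F6, which loses the stannyl sulfinate on warming or on silica gel to give the terminal diene F7. Hydroboration of the terminal alkene with 9-borabicyclo[3.3.1]nonane gives the alkylborane F8, and coupling with PdCl2(dppf), AsPh3 and Cs2CO3 in DMF/THF/H2O under high dilution closes the ring with retention at the vinyl iodide. The fallback comes back to the route at 29, so no sulfone has to be removed.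

Step 20. The intermediate allyl radical or anion may be protonated at C7′ or may rotate, which would cause allylic transposition of the C6′=C7′ alkene or loss of its Z geometry. The fallback changes the order and the mechanism and sets out from 28. Bu4NF first gives the hydroxy acid sulfone F9. PdCl2(dppp) (catalytic) with LiBHEt3 in THF at 0 °C then removes the sulfonyl group through a π-allyl palladium hydride, which delivers hydrogen to the less substituted end. The carboxylate and alkoxide formed by the first two equivalents of hydride are inert. The fallback comes back to the route at 30.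

Step 23. The basic ylide may deprotonate α to the hindered carbonyl (C4 or C6) instead of adding, which would give epimerisation at C6 or recovered ketone; incomplete discrimination of the two ring faces is the second concern. The fallback uses a less basic, more nucleophilic carbenoid and sets out from 31. After deprotonation of the acid with LiN(SiMe3)2 (1 equiv), chloromethyllithium generated from ClCH2I and MeLi·LiBr at −78 °C adds to the ketone and gives the chlorohydrin F10. K2CO3 in MeOH at 0 °C closes the oxirane and the fallback comes back at 32.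

Step 7. Proton transfer from the acidic allylic sulfone CH2 or from the aldehyde α-position to the aza-enolate may compete with carbonyl addition, and dehydration may be incomplete. The fallback is a Horner–Wadsworth–Emmons route and sets out from 4 and 10. Alkylation of triethyl phosphonoacetate with 4 (NaH, DMSO) gives phosphonate F11, and olefination of 10 with F11 (NaH, THF) gives the E-enoate F12 after separation from its Z isomer. iBu2AlH reduces F12 to the allylic alcohol F13, and MnO2 oxidises F13 to the enal, coming back at 13.

## Further compounds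

F1 | step 9 | racemic silyl enol ether cycloadduct (both enantiomers of 16) | CC(C)=CCC[C@]1(C=O)[C@@H]2CC[C@@H](C(O[Si](C)(C)C(C)(C)C)=C2)[C@@H]1CC/C(C)=C\CS(=O)(=O)c3ccccc3.CC(C)=CCC[C@@]1(C=O)[C@H]2CC[C@H](C(O[Si](C)(C)C(C)(C)C)=C2)[C@H]1CC/C(C)=C\CS(=O)(=O)c3ccccc3
F2 | step 9 | racemic keto aldehyde (both enantiomers of 17) | CC(C)=CCC[C@]1(C=O)[C@@H]2CC[C@@H](C(=O)C2)[C@@H]1CC/C(C)=C\CS(=O)(=O)c3ccccc3.CC(C)=CCC[C@@]1(C=O)[C@H]2CC[C@H](C(=O)C2)[C@H]1CC/C(C)=C\CS(=O)(=O)c3ccccc3
F3 | step 9 | racemic keto acid (both enantiomers of 18) | CC(C)=CCC[C@]1(C(=O)O)[C@@H]2CC[C@@H](C(=O)C2)[C@@H]1CC/C(C)=C\CS(=O)(=O)c3ccccc3.CC(C)=CCC[C@@]1(C(=O)O)[C@H]2CC[C@H](C(=O)C2)[C@H]1CC/C(C)=C\CS(=O)(=O)c3ccccc3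
F4 | step 9 | 1-phenylethylammonium salt of acid 18 (one enantiomer of the amine, drawn without its configuration) | CC(C)=CCC[C@]1(C(=O)[O-])[C@@H]2CC[C@@H](C(=O)C2)[C@@H]1CC/C(C)=C\CS(=O)(=O)c3ccccc3.CC([NH3+])c1ccccc1
F5 | step 19 | Z-vinyl iodide, C2 arm (2Z)-3-iodobut-2-en-1-yl | CC(C)=CCC[C@]1(C(=O)OCC[Si](C)(C)C)[C@@H](C/C=C(/C)I)CC[C@@H](O[Si](C)(C)C(C)(C)C)[C@@H]1CC/C(C)=C\CS(=O)(=O)c3ccccc3
F6 | step 19 | β-stannyl sulfone, Bu3SnCH2 on C5′ (both epimers) | CC(C)=CCC[C@]1(C(=O)OCC[Si](C)(C)C)[C@@H](C/C=C(/C)I)CC[C@@H](O[Si](C)(C)C(C)(C)C)[C@@H]1CC/C(C)=C\C(C[Sn](CCCC)(CCCC)CCCC)S(=O)(=O)c3ccccc3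
F7 | step 19 | terminal diene, C6 arm (3Z)-3-methylhexa-3,5-dien-1-yl | CC(C)=CCC[C@]1(C(=O)OCC[Si](C)(C)C)[C@@H](C/C=C(/C)I)CC[C@@H](O[Si](C)(C)C(C)(C)C)[C@@H]1CC/C(C)=C\C=C
F8 | step 19 | alkylborane, 9-borabicyclo[3.3.1]nonan-9-yl on C4′ | CC(C)=CCC[C@]1(C(=O)OCC[Si](C)(C)C)[C@@H](C/C=C(/C)I)CC[C@@H](O[Si](C)(C)C(C)(C)C)[C@@H]1CC/C(C)=C\CCB3C4CCCC3CCC4
F9 | step 20 | macrocyclic hydroxy acid sulfone (PhSO2 on C5′, both epimers) | CC(C)=CCC[C@]1(C(=O)O)[C@H]2C/C=C(/C)CC(S(=O)(=O)c3ccccc3)/C=C(/C)CC[C@H]1[C@@H](CC2)O
F10 | step 23 | chlorohydrin, C5 hydroxyl cis to C9′, CH2Cl cis to the carboxyl | CC(C)=CCC[C@]1(C(=O)O)[C@H]2C/C=C(/C)CC/C=C(/C)CC[C@H]1[C@](CC2)(O)CCl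
F11 | step 7 | ethyl 2-(diethoxyphosphoryl)-6-methylhept-5-enoate | CCOC(=O)C(CCC=C(C)C)P(=O)(OCC)OCC
F12 | step 7 | ethyl (2E,6Z)-6-methyl-2-(4-methylpent-3-en-1-yl)-8-(phenylsulfonyl)octa-2,6-dienoate | CCOC(=O)/C(CCC=C(C)C)=C/CC/C(C)=C\CS(=O)(=O)c1ccccc1
F13 | step 7 | (2E,6Z)-6-methyl-2-(4-methylpent-3-en-1-yl)-8-(phenylsulfonyl)octa-2,6-dien-1-ol | OC/C(CCC=C(C)C)=C/CC/C(C)=C\CS(=O)(=O)c1ccccc1
A1 | alternative 1 | macrobicyclic sulfone, methyl ester, C5 dioxolane (both epimers at C5′) | CC(C)=CCC[C@]1(C(=O)OC)[C@H]2C/C=C(/C)CC(S(=O)(=O)c3ccccc3)/C=C(/C)CC[C@H]1C3(OCCO3)CC2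
A2 | alternative 2 | cis-fused lactone cyclohexanone with quaternary C1 | CC(C)=CCC[C@]12C(=O)OC[C@H]1CCC(=O)[C@@H]2CCOCc1ccc(OC)cc1
A3 | alternative 3 | cyclohex-3-ene-1-carboxylic acid with quaternary C1, C2 ether arm, C5 silyl ether, C6 vinyl | CC(C)=CCC[C@]1(C(=O)O)[C@@H](CCOCc2ccc(OC)cc2)C=C[C@@H](O[Si](C)(C)C(C)(C)C)[C@@H]1C=C
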